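The flavanone's ring C is disconnected at O1–C2 and C4–C4a, which returns it to an aryl cinnamate. The key step uses the twofold axis of ring A through C8 and C5: in a 2-alkyl-5-methoxyresorcinol the oxygens destined to be O1 and the C7 hydroxyl are equivalent, as are C4a and C6. Its mono-cinnamate therefore funnels ortho and para acyl shifts of a photo-Fries rearrangement into one 2'-hydroxychalcone (C4–C4a). A chiral amine–thiourea then closes the pyranone by oxa-Michael addition (O1–C2, 2S) in the same flask. The side-chain stereocentre is taken from (R)-limonene oxide by ring cleavage, one-carbon excision and Negishi coupling.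

Key step: step 11

Assumption: the amine–thiourea pseudoenantiomer, quinidine- or quinine-derived, is taken to be the one that delivers the phenol oxygen to the enone face that gives (2S); the sense is checked on a model chalcone.

Step 1
Reactants: 1 (+)-limonene oxide, (4R)-1-methyl-4-(prop-1-en-2-yl)-7-oxabicyclo[4.1.0]heptane, cis/trans mixture at the epoxide
Product: 2 (3R)-6-oxo-3-(prop-1-en-2-yl)heptanal
Conditions: H5IO6, THF/H2O, 0 °C → rt
Reagents that add atoms: water, O
Why: Periodic acid hydrolyses the epoxide to the 1,2-diol and cleaves it (glycol cleavage) without touching the 1,1-disubstituted alkene, so the ring stereocentre of the terpene becomes C3 of the keto aldehyde unchanged.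

Step 2
Reactants: 2 (3R)-6-oxo-3-(prop-1-en-2-yl)heptanal
Product: 3 (3R)-6-oxo-3-(prop-1-en-2-yl)heptanoic acid
Conditions: NaClO2, NaH2PO4, 2-methyl-2-butene, t-BuOH/H2O, rt
Reagents that add atoms: sodium chlorite, [Na+].[O-]Cl=O
Why: Pinnick oxidation is selective for the aldehyde, the scavenger alkene takes up the hypochlorous acid that would otherwise attack the isopropenyl group, and the stereocentre is β to the carbonyl and cannot epimerise.

Step 3
Reactants: 3 (3R)-6-oxo-3-(prop-1-en-2-yl)heptanoic acid
Product: 5 (5S)-5-(iodomethyl)-6-methylhept-6-en-2-one, via thiohydroxamate ester 4 (not isolated)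
Conditions: 1-hydroxypyridine-2(1H)-thione, DCC, DMAP (cat.), CH2Cl2, 0 °C, dark; then CHI3, benzene, hν (tungsten lamp), 25 °C
Reagents that add atoms: iodoform, IC(I)I; 1-hydroxypyridine-2(1H)-thione, On1ccccc1=S (its atoms stay in intermediate 4 only)
Why: Barton decarboxylative iodination excises the carboxyl carbon, and iodine-atom transfer from iodoform to the primary radical should outrun 3-exo closure onto the neighbouring alkene, so the β-stereocentre is kept (the descriptor becomes S only because CH2I now outranks isopropenyl).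

Step 4
Reactants: 6 5-methoxybenzene-1,3-diol
Product: 7 1-methoxy-3,5-bis(methoxymethoxy)benzene
Conditions: MOMCl, i-Pr2NEt, CH2Cl2, 0 °C → rt
Reagents that add atoms: chloromethyl methyl ether, COCCl
Why: Standard acetal protection of both phenols, chosen because the two methoxymethyl ethers direct the metalation of step 5.

Step 5
Reactants: 7 1-methoxy-3,5-bis(methoxymethoxy)benzene
Product: 9 2-iodo-5-methoxy-1,3-bis(methoxymethoxy)benzene, via aryllithium 8 (not isolated)
Conditions: n-BuLi, THF, 0 °C; then I2, −78 °C → rt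
Reagents that add atoms: iodine, II; n-butyllithium, [Li]CCCC (lithium stays in intermediate 8 only)
Why: Directed ortho-metalation should occur at the carbon flanked by the two chelating methoxymethyl ethers (a stronger pairing than ether plus methoxy), and iodine quench gives the symmetrical iodide.

Step 6
Reactants: 5 (5S)-5-(iodomethyl)-6-methylhept-6-en-2-one; 9 2-iodo-5-methoxy-1,3-bis(methoxymethoxy)benzene
Product: 11 (5R)-5-{[4-methoxy-2,6-bis(methoxymethoxy)phenyl]methyl}-6-methylhept-6-en-2-one, via alkylzinc iodide 10 (not isolated)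
Conditions: Zn dust (activated with 1,2-dibromoethane and Me3SiCl), LiCl, THF, 40 °C; then 9, Pd(OAc)2 (2 mol %), SPhos (4 mol %), THF, 25 → 50 °C
Reagents that add atoms: zinc, [Zn] (held in intermediate 10 only)
Why: Negishi coupling: zinc insertion into the primary iodide tolerates the ketone, the biaryl phosphine lets zerovalent palladium enter the doubly ortho-substituted iodide and promotes fast reductive elimination, and the stereocentre β to the metal is not involved (now R by priority only).

Step 7
Reactants: 11 (5R)-5-{[4-methoxy-2,6-bis(methoxymethoxy)phenyl]methyl}-6-methylhept-6-en-2-one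
Product: 12 (5R)-5-{[4-methoxy-2,6-bis(methoxymethoxy)phenyl]methyl}-2,6-dimethylhept-6-en-2-ol
Conditions: MeMgBr, THF, −78 → 0 °C; aq. NH4Cl
Reagents that add atoms: methylmagnesium bromide, C[Mg]Br
Why: Grignard addition to the methyl ketone gives the tertiary carbinol of the side chain; acetals, aryl ethers and the alkene are inert.

Step 8
Reactants: 12 (5R)-5-{[4-methoxy-2,6-bis(methoxymethoxy)phenyl]methyl}-2,6-dimethylhept-6-en-2-ol
Product: 14 2-[(2R)-5-hydroxy-5-methyl-2-(prop-1-en-2-yl)hexyl]-5-methoxybenzene-1,3-diol, via tris(trimethylsilyl) ether 13 (not isolated)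
Conditions: Me3SiOTf, 2,2'-bipyridyl, CH2Cl2, 0 °C → rt; then H2O/THF, citric acid, rt
Reagents that add atoms: trimethylsilyl trifluoromethanesulfonate, C[Si](C)(C)OS(=O)(=O)C(F)(F)F (silicon held in intermediate 13 only)
Why: Silyl triflate buffered by bipyridyl converts aryl methoxymethyl ethers into aryl silyl ethers without free protic acid, which avoids acid-catalysed closure of the liberated phenol onto the isopropenyl group and ionisation of the tertiary alcohol; the silyl ethers fall off on aqueous work-up.

Step 9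
Reactants: 15 (2E)-3-(2,4-dihydroxyphenyl)prop-2-enoic acid
Product: 17 (2E)-3-[2,4-bis(tert-butyldimethylsilyloxy)phenyl]prop-2-enoic acid, via silyl ester 16 (not isolated)
Conditions: t-BuMe2SiCl, imidazole, DMF, rt, dark; then K2CO3, THF/MeOH/H2O, 0 °C; 1 M HCl to pH 4
Reagents that add atoms: tert-butyldimethylsilyl chloride, CC(C)(C)[Si](C)(C)Cl
Why: Exhaustive silylation followed by selective hydrolysis of the far more labile silyl ester gives the protected acid; the 2-O-silyl group also prevents the Z isomer formed under light in step 11 from lactonising to a coumarin.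

Step 10
Reactants: 14 2-[(2R)-5-hydroxy-5-methyl-2-(prop-1-en-2-yl)hexyl]-5-methoxybenzene-1,3-diol; 17 (2E)-3-[2,4-bis(tert-butyldimethylsilyloxy)phenyl]prop-2-enoic acid
Product: 18 3-hydroxy-2-[(2R)-5-hydroxy-5-methyl-2-(prop-1-en-2-yl)hexyl]-5-methoxyphenyl (2E)-3-[2,4-bis(tert-butyldimethylsilyloxy)phenyl]prop-2-enoate
Conditions: EDC·HCl, DMAP (cat.), 14 in excess (2 equiv, recovered), CH2Cl2, 0 °C → rt
Reagents that add atoms: none
Why: Steglich esterification acylates a phenol and leaves the tertiary alcohol alone; the two phenols of 14 are interchanged by the twofold axis so either gives the same monoester, and the excess of diol holds back diester formation.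

Step 11
Reactants: 18 3-hydroxy-2-[(2R)-5-hydroxy-5-methyl-2-(prop-1-en-2-yl)hexyl]-5-methoxyphenyl (2E)-3-[2,4-bis(tert-butyldimethylsilyloxy)phenyl]prop-2-enoate
Product: 20 (2S)-2-[2,4-bis(tert-butyldimethylsilyloxy)phenyl]-7-hydroxy-8-[(2R)-5-hydroxy-5-methyl-2-(prop-1-en-2-yl)hexyl]-5-methoxy-2,3-dihydro-4H-chromen-4-one, via chalcone 19 (not isolated)
Conditions: hν (300–320 nm, Pyrex), degassed toluene (2 mM), 20 °C; then concentrate to 0.1 M, 1-[3,5-bis(trifluoromethyl)phenyl]-3-(6'-methoxycinchonan-9-yl)thiourea (20 mol %; 9-epi-quinidine or 9-epi-quinine series, using the pseudoenantiomer that gives 2S), toluene, 0 → 25 °C, dark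
Reagents that add atoms: none
Why: Excitation of the cinnamate ester cleaves the aryl-O–acyl bond to a caged phenoxyl/cinnamoyl radical pair that recombines at a ring carbon and tautomerises (photo-Fries rearrangement; closest known cases are hydroxyphenyl cinnamates giving 2'-hydroxychalcones and flavanones), which makes the C4–C4a bond of chalcone 19. The selectivity needed is the site of acyl return, and the substrate secures it: ring A has a twofold axis through the alkylated and the methoxylated carbon, so recombination ortho or para to the ester oxygen gives the same chalcone, while attack at the alkyl-bearing ortho carbon gives a dienone that can only revert. The amine–thiourea then closes ring C by a 6-endo-trig oxa-Michael addition of the 2'-hydroxyl to the enone β-carbon (O1–C2); only this hydroxyl is ortho to the carbonyl, the 4'-hydroxyl cannot reach and the 6'-oxygen is methylated. The C2 stereocentre is set by the catalyst, whose thiourea binds the carbonyl oxygen and whose quinuclidine nitrogen activates the phenol so that oxygen is delivered to one enone face (the one giving 2S); the remote side-chain centre exerts no bias and is untouched. E/Z isomerisation of ester or chalcone is harmless because both isomers funnel into the same closure, high dilution suppresses [2+2] dimerisation, and the hydrogen-bonded 2'-hydroxychalcone sheds excitation by excited-state proton transfer and so should survive the irradiation. Radical pairs that escape the cage only return diol 14, which is recycled.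

Step 12
Reactants: 20 (2S)-2-[2,4-bis(tert-butyldimethylsilyloxy)phenyl]-7-hydroxy-8-[(2R)-5-hydroxy-5-methyl-2-(prop-1-en-2-yl)hexyl]-5-methoxy-2,3-dihydro-4H-chromen-4-one
Product: 21 (2S)-2-(2,4-dihydroxyphenyl)-7-hydroxy-8-[(2R)-5-hydroxy-5-methyl-2-(prop-1-en-2-yl)hexyl]-5-methoxy-2,3-dihydro-4H-chromen-4-one
Conditions: Bu4NF, AcOH (1:1), THF, 0 °C
Reagents that add atoms: none
Why: Fluoride cleaves the two aryl silyl ethers, and the acetic acid buffer keeps the medium from becoming basic enough to open ring C by retro-oxa-Michael reaction and scramble C2; the alkene and the tertiary alcohol are inert.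

Compound list
1 | (+)-limonene oxide, (4R)-1-methyl-4-(prop-1-en-2-yl)-7-oxabicyclo[4.1.0]heptane (cis/trans mixture) | C=C(C)[C@@H]1CCC2(C)OC2C1 | starting material
2 | (3R)-6-oxo-3-(prop-1-en-2-yl)heptanal | C=C(C)[C@H](CCC(C)=O)CC=O | intermediate
3 | (3R)-6-oxo-3-(prop-1-en-2-yl)heptanoic acid | C=C(C)[C@H](CCC(C)=O)CC(=O)O | intermediate
4 | 2-sulfanylidenepyridin-1(2H)-yl (3R)-6-oxo-3-(prop-1-en-2-yl)heptanoate | C=C(C)[C@H](CCC(C)=O)CC(=O)On1ccccc1=S | intermediate
5 | (5S)-5-(iodomethyl)-6-methylhept-6-en-2-one | C=C(C)[C@H](CCC(C)=O)CI | intermediate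
6 | 5-methoxybenzene-1,3-diol | COc1cc(O)cc(O)c1 | starting material
7 | 1-methoxy-3,5-bis(methoxymethoxy)benzene | COCOc1cc(OC)cc(OCOC)c1 | intermediate
8 | [4-methoxy-2,6-bis(methoxymethoxy)phenyl]lithium | COCOc1cc(OC)cc(OCOC)c1[Li] | intermediate
9 | 2-iodo-5-methoxy-1,3-bis(methoxymethoxy)benzene | COCOc1cc(OC)cc(OCOC)c1I | intermediate
10 | [(2S)-3-methyl-2-(3-oxobutyl)but-3-en-1-yl]zinc iodide | C=C(C)[C@H](CCC(C)=O)C[Zn]I | intermediate
11 | (5R)-5-{[4-methoxy-2,6-bis(methoxymethoxy)phenyl]methyl}-6-methylhept-6-en-2-one | C=C(C)[C@H](CCC(C)=O)Cc1c(OCOC)cc(OC)cc1OCOC | intermediate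
12 | (5R)-5-{[4-methoxy-2,6-bis(methoxymethoxy)phenyl]methyl}-2,6-dimethylhept-6-en-2-ol | C=C(C)[C@H](CCC(C)(C)O)Cc1c(OCOC)cc(OC)cc1OCOC | intermediate
13 | {[(5R)-5-{[4-methoxy-2,6-bis(trimethylsilyloxy)phenyl]methyl}-2,6-dimethylhept-6-en-2-yl]oxy}trimethylsilane | C=C(C)[C@H](CCC(C)(C)O[Si](C)(C)C)Cc1c(O[Si](C)(C)C)cc(OC)cc1O[Si](C)(C)C | intermediate
14 | 2-[(2R)-5-hydroxy-5-methyl-2-(prop-1-en-2-yl)hexyl]-5-methoxybenzene-1,3-diol | C=C(C)[C@H](CCC(C)(C)O)Cc1c(O)cc(OC)cc1O | intermediate
15 | (2E)-3-(2,4-dihydroxyphenyl)prop-2-enoic acid | OC(=O)/C=C/c1ccc(O)cc1O | starting material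
16 | tert-butyldimethylsilyl (2E)-3-[2,4-bis(tert-butyldimethylsilyloxy)phenyl]prop-2-enoate | CC(C)(C)[Si](C)(C)OC(=O)/C=C/c1ccc(O[Si](C)(C)C(C)(C)C)cc1O[Si](C)(C)C(C)(C)C | intermediate
17 | (2E)-3-[2,4-bis(tert-butyldimethylsilyloxy)phenyl]prop-2-enoic acid | OC(=O)/C=C/c1ccc(O[Si](C)(C)C(C)(C)C)cc1O[Si](C)(C)C(C)(C)C | intermediate
18 | 3-hydroxy-2-[(2R)-5-hydroxy-5-methyl-2-(prop-1-en-2-yl)hexyl]-5-methoxyphenyl (2E)-3-[2,4-bis(tert-butyldimethylsilyloxy)phenyl]prop-2-enoate | C=C(C)[C@H](CCC(C)(C)O)Cc1c(O)cc(OC)cc1OC(=O)/C=C/c1ccc(O[Si](C)(C)C(C)(C)C)cc1O[Si](C)(C)C(C)(C)C | intermediate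
19 | (2E)-3-[2,4-bis(tert-butyldimethylsilyloxy)phenyl]-1-{2,4-dihydroxy-3-[(2R)-5-hydroxy-5-methyl-2-(prop-1-en-2-yl)hexyl]-6-methoxyphenyl}prop-2-en-1-one | C=C(C)[C@H](CCC(C)(C)O)Cc1c(O)cc(OC)c(C(=O)/C=C/c2ccc(O[Si](C)(C)C(C)(C)C)cc2O[Si](C)(C)C(C)(C)C)c1O | intermediate
20 | (2S)-2-[2,4-bis(tert-butyldimethylsilyloxy)phenyl]-7-hydroxy-8-[(2R)-5-hydroxy-5-methyl-2-(prop-1-en-2-yl)hexyl]-5-methoxy-2,3-dihydro-4H-chromen-4-one | C=C(C)[C@H](CCC(C)(C)O)Cc1c(O)cc(OC)c2c1O[C@H](c1ccc(O[Si](C)(C)C(C)(C)C)cc1O[Si](C)(C)C(C)(C)C)CC2=O | intermediate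
21 | (2S)-2-(2,4-dihydroxyphenyl)-7-hydroxy-8-[(2R)-5-hydroxy-5-methyl-2-(prop-1-en-2-yl)hexyl]-5-methoxy-2,3-dihydro-4H-chromen-4-one | C=C(C)[C@H](CCC(C)(C)O)Cc1c(O)cc(OC)c2c1O[C@H](c1ccc(O)cc1O)CC2=O | target

Total step count: 12. Longest linear sequence: 9 steps (1, 2, 3, 6, 7, 8, 10, 11, 12).

Steps most likely to fail

Step 11. The process most likely to spoil it is poor facial selectivity in the oxa-Michael closure: an unactivated, electron-rich chalcone carrying a second free phenol may bind the catalyst loosely, and reversible ring opening erodes whatever selectivity is reached. Inefficient acyl migration is the lesser concern. The fallback gives up asymmetric induction for separation with recycling. It sets out from 18, which is irradiated as in step 11, and the ring is then closed with an achiral base (DBU 10 mol %, toluene, 25 °C). This should give 20 together with its C2 epimer, (2R)-2-[2,4-bis(tert-butyldimethylsilyloxy)phenyl]-7-hydroxy-8-[(2R)-5-hydroxy-5-methyl-2-(prop-1-en-2-yl)hexyl]-5-methoxy-2,3-dihydro-4H-chromen-4-one F1. The two diastereomers are separated by preparative HPLC, and F1 is returned to the same base, which re-equilibrates it through chalcone 19 for another pass. The route is rejoined at 20.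

Step 6. The alkyl(aryl)palladium intermediate may undergo β-hydride elimination, since its β-hydrogen is allylic and reductive elimination at the doubly ortho-substituted aryl is slow. That would give a diene and, through re-insertion, erode the configuration of the side-chain centre. The fallback replaces cross-coupling by an SN2 alkylation with no metal hydride pathway. It sets out from 5, which is ketalised (ethylene glycol, PPTS, benzene, reflux) to 2-[(3S)-3-(iodomethyl)-4-methylpent-4-en-1-yl]-2-methyl-1,3-dioxolane F2. Aryllithium 8, made from 7 with n-BuLi as in step 5, is alkylated with F2 in THF/DMPU (0 → 25 °C) to give 2-[(3R)-3-{[4-methoxy-2,6-bis(methoxymethoxy)phenyl]methyl}-4-methylpent-4-en-1-yl]-2-methyl-1,3-dioxolane F3. Hydrolysis of the ketal (PPTS, acetone/H2O, 50 °C) comes back to the route at 11.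

Step 3. The alkyl radical may be captured by the thiocarbonyl group of unreacted ester, giving the 2-pyridyl sulfide in competition with iodine transfer, and the light-sensitive ester may decompose before the chain is established. The fallback couples the acid directly instead of passing through the iodide. It sets out from 3, which is converted (N-hydroxyphthalimide, DIC, DMAP cat., CH2Cl2) into the redox-active ester 1,3-dioxo-1,3-dihydro-2H-isoindol-2-yl (3R)-6-oxo-3-(prop-1-en-2-yl)heptanoate F4. Aryllithium 8 (from 7, n-BuLi) is transmetalated with ZnCl2 to chloro[4-methoxy-2,6-bis(methoxymethoxy)phenyl]zinc F5. Nickel-catalysed decarboxylative arylation of F4 with F5 (NiCl2·DME 20 mol %, 4,4'-di-tert-butyl-2,2'-bipyridine 40 mol %, THF/DMF, 25 °C) comes back to the route at 11, bypassing 5, 9 and step 6.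

Further compounds
F1 | step 11 | (2R)-2-[2,4-bis(tert-butyldimethylsilyloxy)phenyl]-7-hydroxy-8-[(2R)-5-hydroxy-5-methyl-2-(prop-1-en-2-yl)hexyl]-5-methoxy-2,3-dihydro-4H-chromen-4-one | C=C(C)[C@H](CCC(C)(C)O)Cc1c(O)cc(OC)c2c1O[C@@H](c1ccc(O[Si](C)(C)C(C)(C)C)cc1O[Si](C)(C)C(C)(C)C)CC2=O
F2 | step 6 | 2-[(3S)-3-(iodomethyl)-4-methylpent-4-en-1-yl]-2-methyl-1,3-dioxolane | C=C(C)[C@H](CCC1(C)OCCO1)CI
F3 | step 6 | 2-[(3R)-3-{[4-methoxy-2,6-bis(methoxymethoxy)phenyl]methyl}-4-methylpent-4-en-1-yl]-2-methyl-1,3-dioxolane | C=C(C)[C@H](CCC1(C)OCCO1)Cc1c(OCOC)cc(OC)cc1OCOC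
F4 | step 3 | 1,3-dioxo-1,3-dihydro-2H-isoindol-2-yl (3R)-6-oxo-3-(prop-1-en-2-yl)heptanoate | C=C(C)[C@H](CCC(C)=O)CC(=O)ON1C(=O)c2ccccc2C1=O
F5 | step 3 | chloro[4-methoxy-2,6-bis(methoxymethoxy)phenyl]zinc | COCOc1cc(OC)cc(OCOC)c1[Zn]Cl
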